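**Retrosynthetic overview**
1. Target 39 ⇐ pentabenzyl trimethyl ester 36 (LiOH, then BCl3/C6HMe5). Its (E)-enol ether C=C ⇐ Still–Gennari olefination of a 3'-O–CH(P)CO2Me phosphonate (Rh O–H insertion at 3'-OH) with 3,4-bis(benzyloxy)benzaldehyde.
2. C2–H (cis to the C1 aryl) ⇐ Krapcho loss of one ester from a C2 gem-diester. C3=C4 ⇐ dehydration of a C3 carbinol; C2 is quaternary, so elimination can only go toward C4.
3. Ring B is the only ring built (the three benzene rings are bought) ⇐ one malonate carbon as C2: C1–C2 by 1,6-addition to a p-quinone methide, C2–C3 by aldol onto the ortho-tethered arylpyruvate ketone. The feature used: the free 4'-OH of the pendant ring is para to C1, so C1 can be a quinone methide carbon, and C2 lies between C1 and C3.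
4. Key-step precursor ⇐ sulfinate at C1, Heck reaction (C4a–C4) with methyl 2-acetoxyacrylate, aryllithium + aldehyde (C1–C1').

Key step: step 10

**Remarks on the chemistry (assumptions)**
- Sense of induction: the quinine-derived squaramide is written; if the first adduct has the opposite configuration at C1, the quinidine-derived pseudo-enantiomer is used.
- The arylpyruvate enters the key step as its O-acetyl enol. A free arylpyruvate is mostly enol, more acidic than dimethyl malonate, and its enol oxygen sits cis to the ortho carbon C1, where it would close onto the quinone methide (1H-isochromene). The ketone is released in the same flask once C1–C2 exists.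
- Phenol ethers: benzyl on ring A, later on 4'-O and on the caffeoyl ring (all removed last); allyl on 3'-O (removed alone by Pd(0)); MOM on 4'-O until the key step.

**Route**

Step 1
Reactants: 1 5-bromo-2-hydroxybenzaldehyde; 2 chloromethyl methyl ether
Product: 3 5-bromo-2-(methoxymethoxy)benzaldehyde
Conditions: MOMCl, i-Pr2NEt, CH2Cl2, 0 °C → rt
Reagents that add atoms: chloromethyl methyl ether (2), COCCl
Why: Williamson-type O-alkylation (MOM ether formation) of the phenol, which covers the oxygen that becomes the free 4'-OH of the key step with a group that later falls to acid alone.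

Step 2
Reactants: 3; 4 m-chloroperoxybenzoic acid
Product: 6 5-bromo-2-(methoxymethoxy)phenol, via aryl formate 5 (not isolated)
Conditions: mCPBA, CH2Cl2, rt; aq. Na2SO3/NaHCO3 wash; then K2CO3 (cat.), MeOH, rt
Reagents that add atoms: m-chloroperoxybenzoic acid (4), O=C(OO)c1cccc(Cl)c1
Why: Baeyer–Villiger (Dakin-type) oxidation in which the electron-rich 2-alkoxyaryl group migrates to oxygen, followed by base-catalysed methanolysis of the formate, turns CHO into the OH that becomes 3'-O.

Step 3
Reactants: 6; 7 allyl bromide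
Product: 8 2-(allyloxy)-4-bromo-1-(methoxymethoxy)benzene
Conditions: allyl bromide, K2CO3, DMF, rt
Reagents that add atoms: allyl bromide (7), C=CCBr
Why: Williamson ether synthesis; allyl is chosen for 3'-O because it is the one phenol ether that Pd(0) can later remove beside benzyl ethers and alkenes.

Step 4
Reactants: 9 3,4-bis(benzyloxy)benzaldehyde; 10 bromine
Product: 11 4,5-bis(benzyloxy)-2-bromobenzaldehyde
Conditions: Br2, NaOAc, AcOH, rt
Reagents that add atoms: bromine (10), BrBr
Why: Electrophilic aromatic bromination should occur at C6 (para to the 3-benzyloxy group, ortho to CHO), as with veratraldehyde, and NaOAc buffers the HBr so that the benzyl ethers survive.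

Step 5
Reactants: 8; 11
Product: 13 [3-(allyloxy)-4-(methoxymethoxy)phenyl][4,5-bis(benzyloxy)-2-bromophenyl]methanol (racemic), via aryllithium 12 (not isolated)
Conditions: n-BuLi, THF, −78 °C; then 11, −78 → −20 °C; H2O
Reagents that add atoms: 4,5-bis(benzyloxy)-2-bromobenzaldehyde (11), O=Cc1cc(OCc2ccccc2)c(OCc2ccccc2)cc1Br
Why: Bromine–lithium exchange and 1,2-addition of the aryllithium to the aldehyde make the C1–C1' bond; the metal is placed on the pendant ring so that no 2-bromoaryllithium (which would collapse to an aryne) is needed, and the carbinol centre is made racemic because it becomes planar in step 10.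

Step 6
Reactants: 13; 14 p-toluenesulfinic acid (freshly liberated from its sodium salt)
Product: 15 2-(allyloxy)-4-{[4,5-bis(benzyloxy)-2-bromophenyl](4-methylbenzenesulfonyl)methyl}-1-(methoxymethoxy)benzene (racemic)
Conditions: p-TolSO2H, MgSO4, CH2Cl2, rt
Reagents that add atoms: p-toluenesulfinic acid (14), Cc1ccc(cc1)S(=O)O
Why: SN1 substitution: the sulfinic acid ionises the carbinol to a benzhydryl cation stabilised by a para oxygen on each ring, and sulfinate captures it at sulfur to give the sulfone, the acid-stable resting form.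

Step 7
Reactants: 16 methyl pyruvate; 17 acetic anhydride
Product: 18 methyl 2-acetoxyacrylate
Conditions: Ac2O, p-TsOH (cat.), 120 °C, AcOH distilled off
Reagents that add atoms: acetic anhydride (17), CC(=O)OC(C)=O
Why: Acid-catalysed enol acetylation of the α-keto ester gives the captodative acrylate that serves as an O-protected pyruvate unit.

Step 8
Reactants: 15; 18
Product: 19 methyl (Z)-2-acetoxy-3-{2-[[3-(allyloxy)-4-(methoxymethoxy)phenyl](4-methylbenzenesulfonyl)methyl]-4,5-bis(benzyloxy)phenyl}acrylate (racemic at the sulfonyl carbon)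
Conditions: Pd(OAc)2, P(o-tol)3, NaOAc, DMF, 100 °C
Reagents that add atoms: methyl 2-acetoxyacrylate (18), C=C(OC(C)=O)C(=O)OC
Why: Mizoroki–Heck reaction: the arylpalladium adds to the CH2 terminus of the 1,1-disubstituted acrylate and β-hydride elimination gives the α-acetoxycinnamate (C4a–C4 bond), i.e. the arylpyruvate as its enol acetate; acetate as base leaves the sulfonyl C–H, the MOM and the allyl ether untouched.

Step 9
Reactants: 19
Product: 20 methyl (Z)-2-acetoxy-3-{2-[[3-(allyloxy)-4-hydroxyphenyl](4-methylbenzenesulfonyl)methyl]-4,5-bis(benzyloxy)phenyl}acrylate (racemic at the sulfonyl carbon; the key-step precursor, the arylpyruvate sulfone as its enol acetate)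
Conditions: TFA/CH2Cl2/H2O (10:40:1), 0 °C → rt; neutral work-up
Reagents that add atoms: none
Why: Acidolysis of the MOM acetal frees the 4'-OH while the sulfone (itself made under acid), the enol acetate, the benzyl and the allyl ethers are stable to TFA, and since no base is present no quinone methide forms before step 10.

Step 10
Reactants: 20; 21 dimethyl malonate
Product: 25 trimethyl (1R)-1-[3-(allyloxy)-4-hydroxyphenyl]-6,7-bis(benzyloxy)-3-hydroxy-1,2,3,4-tetrahydronaphthalene-2,2,3-tricarboxylate (C3 epimers), via quinone methide 22 (not isolated), via enol acetate adduct 23 (not isolated), via keto ester adduct 24 (not isolated)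
Conditions: (i) quinine-derived 3,5-bis(trifluoromethyl)phenyl squaramide (10 mol %), 21 (2 equiv), aq. K2CO3, toluene, 0 °C; (ii) MeOH, K2CO3, 0 °C → rt; pH 5 buffer quench at 0 °C
Reagents that add atoms: dimethyl malonate (21), COC(=O)CC(=O)OC
Why: Proposed new method: carbonate deprotonates the 4'-OH of 20 and the phenoxide expels p-toluenesulfinate to give quinone methide 22, whose exocyclic carbon (C1) takes the catalyst-bound malonate (C1–C2) and re-aromatises the phenol ring to 23; methanolysis of the enol acetate in the same flask then releases the arylpyruvate ketone (24), and the remaining malonate C–H, as its enolate, adds to that ketone carbon (C2–C3). The closest known chemistry is the organocatalytic enantioselective 1,6-addition of malonates to p-quinone methides generated in situ from such sulfones, joined here to a base-mediated Michael/aldol-type domino closure that has not been run onto an α-keto ester in this setting. Ring B is closed in a 6-exo-trig mode (6-enolexo, the carbonyl oxygen staying outside the ring). C1 is the only centre that must be controlled and is set by the catalyst, whose squaramide N–H bonds hold the quinone methide carbonyl while the protonated quinuclidine delivers the malonate to one face; the C3 carbinol forms as whichever epimer is more stable and is erased in step 12. The step needs attack of malonate carbon at C1 before any side-chain oxygen can reach C1, and aldol at the ketone in preference to a 5-exo Michael closure onto C4: the first is secured by keeping the pyruvate as its O-acetyl enol (neither acidic nor nucleophilic) until C1–C2 exists, the second by the enol acetate being a poor acceptor whereas the freed α-keto ester is the most electrophilic carbonyl of the molecule and sits in six-ring distance of the malonate carbon.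

Step 11
Reactants: 25; 26 benzyl bromide
Product: 27 trimethyl (1R)-1-[3-(allyloxy)-4-(benzyloxy)phenyl]-6,7-bis(benzyloxy)-3-hydroxy-1,2,3,4-tetrahydronaphthalene-2,2,3-tricarboxylate (C3 epimers)
Conditions: BnBr, K2CO3, acetone, rt
Reagents that add atoms: benzyl bromide (26), BrCc1ccccc1
Why: Williamson benzylation of the only phenol (the tertiary alcohol does not react), which also removes the phenoxide that a retro-1,6-addition would need, so C1 is configurationally safe from here on.

Step 12
Reactants: 27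
Product: 28 trimethyl (1R)-1-[3-(allyloxy)-4-(benzyloxy)phenyl]-6,7-bis(benzyloxy)-1,2-dihydronaphthalene-2,2,3-tricarboxylate
Conditions: SOCl2, pyridine, CH2Cl2, 0 °C → rt
Reagents that add atoms: none
Why: E2 dehydration through the chlorosulfite: C2 is quaternary, so pyridine can take only a C4 proton and the double bond lands at C3=C4 in conjugation with ring A and the C3 ester; a basic, non-ionising method is used because acid could fragment the C1–C2 bond through the stabilised benzhydryl cation.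

Step 13
Reactants: 28
Product: 30 dimethyl (1R,2S)-1-[3-(allyloxy)-4-(benzyloxy)phenyl]-6,7-bis(benzyloxy)-1,2-dihydronaphthalene-2,3-dicarboxylate (trans), via cis-diester 29 (not isolated)
Conditions: LiCl, H2O, DMSO, 130 °C; then DBU (cat.), toluene, rt
Reagents that add atoms: none
Why: Krapcho dealkoxycarbonylation: chloride demethylates one geminal ester, CO2 is lost and the dienolate is protonated at C2; DBU then equilibrates the C2 epimers through the same dienolate to the more stable trans-(1R,2S) diester, the fixed C1 centre being the controlling element.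

Step 14
Reactants: 30
Product: 31 dimethyl (1R,2S)-1-[4-(benzyloxy)-3-hydroxyphenyl]-6,7-bis(benzyloxy)-1,2-dihydronaphthalene-2,3-dicarboxylate
Conditions: Pd(PPh3)4 (cat.), morpholine, THF, rt
Reagents that add atoms: none
Why: Tsuji–Trost deallylation: Pd(0) ionises the aryl allyl ether and morpholine traps the π-allyl, freeing 3'-OH without touching benzyl ethers, esters or the ring alkene.

Step 15
Reactants: 32 methyl 2-[bis(2,2,2-trifluoroethoxy)phosphoryl]acetate; 33 4-acetamidobenzenesulfonyl azide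
Product: 34 methyl 2-[bis(2,2,2-trifluoroethoxy)phosphoryl]-2-diazoacetate
Conditions: p-ABSA, DBU, MeCN, 0 °C → rt
Reagents that add atoms: 4-acetamidobenzenesulfonyl azide (33), CC(=O)Nc1ccc(cc1)S(=O)(=O)N=[N+]=[N-]
Why: Regitz diazo transfer from the sulfonyl azide to the doubly activated methylene of the Still–Gennari phosphonate.

Step 16
Reactants: 31; 34
Product: 35 dimethyl (1R,2S)-1-{4-(benzyloxy)-3-[1-[bis(2,2,2-trifluoroethoxy)phosphoryl]-2-methoxy-2-oxoethoxy]phenyl}-6,7-bis(benzyloxy)-1,2-dihydronaphthalene-2,3-dicarboxylate (both epimers at the P-bearing carbon)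
Conditions: Rh2(OAc)4 (2 mol %), toluene, 80 °C, slow addition of 34
Reagents that add atoms: methyl 2-[bis(2,2,2-trifluoroethoxy)phosphoryl]-2-diazoacetate (34), COC(=O)C(=[N+]=[N-])P(=O)(OCC(F)(F)F)OCC(F)(F)F
Why: Rhodium-carbenoid O–H insertion into the phenol gives the α-aryloxy phosphonoacetate (the new centre is a mixture and is destroyed in step 17); phenol O–H insertion should be faster than addition to the electron-poor trisubstituted alkene or C–H insertion.

Step 17
Reactants: 35; 9
Product: 36 dimethyl (1R,2S)-1-{4-(benzyloxy)-3-[[(E)-1-[3,4-bis(benzyloxy)phenyl]-3-methoxy-3-oxoprop-1-en-2-yl]oxy]phenyl}-6,7-bis(benzyloxy)-1,2-dihydronaphthalene-2,3-dicarboxylate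
Conditions: KHMDS (1.0 equiv), 18-crown-6, THF, −78 °C; then 9; aq. NH4Cl
Reagents that add atoms: 3,4-bis(benzyloxy)benzaldehyde (9), O=Cc1ccc(OCc2ccccc2)c(OCc2ccccc2)c1
Why: Still–Gennari variant of the Horner–Wadsworth–Emmons reaction: the trifluoroethyl phosphonate anion adds irreversibly and eliminates fast, which under kinetic control should give the alkene with aryl cis to the ester, i.e. the (E)-enol ether; one equivalent of base at −78 °C takes the phosphonate C–H (the most acidic) and leaves C2–H alone.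

Step 18
Reactants: 36; 37 lithium hydroxide
Product: 38 (1R,2S)-1-{4-(benzyloxy)-3-[[(E)-2-[3,4-bis(benzyloxy)phenyl]-1-carboxyethenyl]oxy]phenyl}-6,7-bis(benzyloxy)-1,2-dihydronaphthalene-2,3-dicarboxylic acid
Conditions: LiOH, THF/MeOH/H2O, rt → 40 °C, Ar; then aq. HCl to pH 2
Reagents that add atoms: lithium hydroxide (37), [Li+].[OH-]
Why: Saponification (BAc2) of the three methyl esters while all phenols are still benzylated, so no catechol is exposed to base; C2 is already the thermodynamic trans epimer.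

Step 19
Reactants: 38
Product: 39 (1R,2S)-1-{3-[[(E)-1-carboxy-2-(3,4-dihydroxyphenyl)ethenyl]oxy]-4-hydroxyphenyl}-6,7-dihydroxy-1,2-dihydronaphthalene-2,3-dicarboxylic acid (CNP0241205.1)
Conditions: BCl3, pentamethylbenzene, CH2Cl2, −78 → −40 °C; then H2O; reversed-phase purification
Reagents that add atoms: none
Why: Lewis acid debenzylation: BCl3 cleaves the five aryl benzyl ethers at low temperature and pentamethylbenzene takes up the benzyl cations, conditions that should leave the enol ether, both alkenes and the C1/C2 centres untouched (hydrogenolysis is excluded by the two C=C bonds).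

**Compound list**
1 | 5-bromo-2-hydroxybenzaldehyde | O=Cc1cc(Br)ccc1O | starting material
2 | chloromethyl methyl ether | COCCl | starting material
3 | 5-bromo-2-(methoxymethoxy)benzaldehyde | O=Cc1cc(Br)ccc1OCOC | intermediate
4 | m-chloroperoxybenzoic acid | O=C(OO)c1cccc(Cl)c1 | starting material
5 | 5-bromo-2-(methoxymethoxy)phenyl formate | O=COc1cc(Br)ccc1OCOC | intermediate (not isolated)
6 | 5-bromo-2-(methoxymethoxy)phenol | Oc1cc(Br)ccc1OCOC | intermediate
7 | allyl bromide | C=CCBr | starting material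
8 | 2-(allyloxy)-4-bromo-1-(methoxymethoxy)benzene | C=CCOc1cc(Br)ccc1OCOC | intermediate
9 | 3,4-bis(benzyloxy)benzaldehyde | O=Cc1ccc(OCc2ccccc2)c(OCc2ccccc2)c1 | starting material
10 | bromine | BrBr | starting material
11 | 4,5-bis(benzyloxy)-2-bromobenzaldehyde | O=Cc1cc(OCc2ccccc2)c(OCc2ccccc2)cc1Br | intermediate
12 | [3-(allyloxy)-4-(methoxymethoxy)phenyl]lithium | [Li]c1ccc(OCOC)c(OCC=C)c1 | intermediate (not isolated)
13 | [3-(allyloxy)-4-(methoxymethoxy)phenyl][4,5-bis(benzyloxy)-2-bromophenyl]methanol (racemic) | OC(c1ccc(OCOC)c(OCC=C)c1)c1cc(OCc2ccccc2)c(OCc2ccccc2)cc1Br | intermediate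
14 | p-toluenesulfinic acid | Cc1ccc(cc1)S(=O)O | starting material
15 | 2-(allyloxy)-4-{[4,5-bis(benzyloxy)-2-bromophenyl](4-methylbenzenesulfonyl)methyl}-1-(methoxymethoxy)benzene (racemic) | Cc1ccc(cc1)S(=O)(=O)C(c1ccc(OCOC)c(OCC=C)c1)c1cc(OCc2ccccc2)c(OCc2ccccc2)cc1Br | intermediate
16 | methyl pyruvate | CC(=O)C(=O)OC | starting material
17 | acetic anhydride | CC(=O)OC(C)=O | starting material
18 | methyl 2-acetoxyacrylate | C=C(OC(C)=O)C(=O)OC | intermediate
19 | methyl (Z)-2-acetoxy-3-{2-[[3-(allyloxy)-4-(methoxymethoxy)phenyl](tosyl)methyl]-4,5-bis(benzyloxy)phenyl}acrylate (racemic at the sulfonyl carbon) | COC(=O)/C(OC(C)=O)=C/c1cc(OCc2ccccc2)c(OCc2ccccc2)cc1C(c1ccc(OCOC)c(OCC=C)c1)S(=O)(=O)c1ccc(C)cc1 | intermediate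
20 | methyl (Z)-2-acetoxy-3-{2-[[3-(allyloxy)-4-hydroxyphenyl](tosyl)methyl]-4,5-bis(benzyloxy)phenyl}acrylate (racemic at the sulfonyl carbon) | COC(=O)/C(OC(C)=O)=C/c1cc(OCc2ccccc2)c(OCc2ccccc2)cc1C(c1ccc(O)c(OCC=C)c1)S(=O)(=O)c1ccc(C)cc1 | intermediate (key-step precursor)
21 | dimethyl malonate | COC(=O)CC(=O)OC | starting material
22 | methyl (Z)-2-acetoxy-3-{2-[(3-(allyloxy)-4-oxocyclohexa-2,5-dien-1-ylidene)methyl]-4,5-bis(benzyloxy)phenyl}acrylate (p-quinone methide) | COC(=O)/C(OC(C)=O)=C/c1cc(OCc2ccccc2)c(OCc2ccccc2)cc1C=C1C=CC(=O)C(OCC=C)=C1 | intermediate (not isolated)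
23 | dimethyl 2-{(R)-[3-(allyloxy)-4-hydroxyphenyl][2-[(Z)-2-acetoxy-3-methoxy-3-oxoprop-1-enyl]-4,5-bis(benzyloxy)phenyl]methyl}malonate | COC(=O)/C(OC(C)=O)=C/c1cc(OCc2ccccc2)c(OCc2ccccc2)cc1[C@@H](c1ccc(O)c(OCC=C)c1)C(C(=O)OC)C(=O)OC | intermediate (not isolated)
24 | dimethyl 2-{(R)-[3-(allyloxy)-4-hydroxyphenyl][4,5-bis(benzyloxy)-2-(3-methoxy-2,3-dioxopropyl)phenyl]methyl}malonate | COC(=O)C(=O)Cc1cc(OCc2ccccc2)c(OCc2ccccc2)cc1[C@@H](c1ccc(O)c(OCC=C)c1)C(C(=O)OC)C(=O)OC | intermediate (not isolated)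
25 | trimethyl (1R)-1-[3-(allyloxy)-4-hydroxyphenyl]-6,7-bis(benzyloxy)-3-hydroxy-1,2,3,4-tetrahydronaphthalene-2,2,3-tricarboxylate (C3 not defined) | COC(=O)C1(O)Cc2cc(OCc3ccccc3)c(OCc3ccccc3)cc2[C@@H](c2ccc(O)c(OCC=C)c2)C1(C(=O)OC)C(=O)OC | intermediate (key-step product)
26 | benzyl bromide | BrCc1ccccc1 | starting material
27 | trimethyl (1R)-1-[3-(allyloxy)-4-(benzyloxy)phenyl]-6,7-bis(benzyloxy)-3-hydroxy-1,2,3,4-tetrahydronaphthalene-2,2,3-tricarboxylate (C3 not defined) | COC(=O)C1(O)Cc2cc(OCc3ccccc3)c(OCc3ccccc3)cc2[C@@H](c2ccc(OCc3ccccc3)c(OCC=C)c2)C1(C(=O)OC)C(=O)OC | intermediate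
28 | trimethyl (1R)-1-[3-(allyloxy)-4-(benzyloxy)phenyl]-6,7-bis(benzyloxy)-1,2-dihydronaphthalene-2,2,3-tricarboxylate | COC(=O)C1=Cc2cc(OCc3ccccc3)c(OCc3ccccc3)cc2[C@@H](c2ccc(OCc3ccccc3)c(OCC=C)c2)C1(C(=O)OC)C(=O)OC | intermediate
29 | dimethyl (1R,2R)-1-[3-(allyloxy)-4-(benzyloxy)phenyl]-6,7-bis(benzyloxy)-1,2-dihydronaphthalene-2,3-dicarboxylate (cis) | COC(=O)C1=Cc2cc(OCc3ccccc3)c(OCc3ccccc3)cc2[C@@H](c2ccc(OCc3ccccc3)c(OCC=C)c2)[C@H]1C(=O)OC | intermediate (not isolated)
30 | dimethyl (1R,2S)-1-[3-(allyloxy)-4-(benzyloxy)phenyl]-6,7-bis(benzyloxy)-1,2-dihydronaphthalene-2,3-dicarboxylate (trans) | COC(=O)C1=Cc2cc(OCc3ccccc3)c(OCc3ccccc3)cc2[C@@H](c2ccc(OCc3ccccc3)c(OCC=C)c2)[C@@H]1C(=O)OC | intermediate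
31 | dimethyl (1R,2S)-1-[4-(benzyloxy)-3-hydroxyphenyl]-6,7-bis(benzyloxy)-1,2-dihydronaphthalene-2,3-dicarboxylate | COC(=O)C1=Cc2cc(OCc3ccccc3)c(OCc3ccccc3)cc2[C@@H](c2ccc(OCc3ccccc3)c(O)c2)[C@@H]1C(=O)OC | intermediate
32 | methyl 2-[bis(2,2,2-trifluoroethoxy)phosphoryl]acetate | COC(=O)CP(=O)(OCC(F)(F)F)OCC(F)(F)F | starting material
33 | 4-acetamidobenzenesulfonyl azide | CC(=O)Nc1ccc(cc1)S(=O)(=O)N=[N+]=[N-] | starting material
34 | methyl 2-[bis(2,2,2-trifluoroethoxy)phosphoryl]-2-diazoacetate | COC(=O)C(=[N+]=[N-])P(=O)(OCC(F)(F)F)OCC(F)(F)F | intermediate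
35 | dimethyl (1R,2S)-1-{4-(benzyloxy)-3-[1-[bis(2,2,2-trifluoroethoxy)phosphoryl]-2-methoxy-2-oxoethoxy]phenyl}-6,7-bis(benzyloxy)-1,2-dihydronaphthalene-2,3-dicarboxylate (P-bearing carbon not defined) | COC(=O)C1=Cc2cc(OCc3ccccc3)c(OCc3ccccc3)cc2[C@@H](c2ccc(OCc3ccccc3)c(OC(C(=O)OC)P(=O)(OCC(F)(F)F)OCC(F)(F)F)c2)[C@@H]1C(=O)OC | intermediate
36 | dimethyl (1R,2S)-1-{4-(benzyloxy)-3-[[(E)-1-[3,4-bis(benzyloxy)phenyl]-3-methoxy-3-oxoprop-1-en-2-yl]oxy]phenyl}-6,7-bis(benzyloxy)-1,2-dihydronaphthalene-2,3-dicarboxylate | COC(=O)C1=Cc2cc(OCc3ccccc3)c(OCc3ccccc3)cc2[C@@H](c2ccc(OCc3ccccc3)c(O/C(=C/c3ccc(OCc4ccccc4)c(OCc4ccccc4)c3)C(=O)OC)c2)[C@@H]1C(=O)OC | intermediate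
37 | lithium hydroxide | [Li+].[OH-] | starting material
38 | (1R,2S)-1-{4-(benzyloxy)-3-[[(E)-2-[3,4-bis(benzyloxy)phenyl]-1-carboxyethenyl]oxy]phenyl}-6,7-bis(benzyloxy)-1,2-dihydronaphthalene-2,3-dicarboxylic acid | O=C(O)C1=Cc2cc(OCc3ccccc3)c(OCc3ccccc3)cc2[C@@H](c2ccc(OCc3ccccc3)c(O/C(=C/c3ccc(OCc4ccccc4)c(OCc4ccccc4)c3)C(=O)O)c2)[C@@H]1C(=O)O | intermediate
39 | (1R,2S)-1-{3-[[(E)-1-carboxy-2-(3,4-dihydroxyphenyl)ethenyl]oxy]-4-hydroxyphenyl}-6,7-dihydroxy-1,2-dihydronaphthalene-2,3-dicarboxylic acid | O=C(O)C1=Cc2cc(O)c(O)cc2[C@@H](c2ccc(O)c(O/C(=C/c3ccc(O)c(O)c3)C(=O)O)c2)[C@@H]1C(=O)O | target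

**Step count**
Total: 19 steps. Longest linear sequence: 16 steps (1, 2, 3, 5, 6, 8, 9, 10, 11, 12, 13, 14, 16, 17, 18, 19), from 5-bromo-2-hydroxybenzaldehyde.

**Steps most likely to fail, with fallbacks**

Step 10 (one-pot 1,6-addition / enol-ester cleavage / aldol). What may go wrong:
- the enol acetate is cleaved too early under the basic first stage, so that the side-chain enolate oxygen closes onto C1;
- after release of the ketone the aldol closure is incomplete or reverts (retro-aldol);
- malonate is lost again from C1 through the free phenoxide, which erodes the enantiomeric purity.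

The fallback makes the two bonds one at a time with known reactions. It sets out from sulfone 15. The MOM group is removed (TFA, CH2Cl2, H2O) to give 2-(allyloxy)-4-{[4,5-bis(benzyloxy)-2-bromophenyl](4-methylbenzenesulfonyl)methyl}phenol F1. This substrate carries no side chain, and the established squaramide-catalysed 1,6-addition of 21 (aq. K2CO3, toluene) should give dimethyl 2-{(R)-[3-(allyloxy)-4-hydroxyphenyl][4,5-bis(benzyloxy)-2-bromophenyl]methyl}malonate F2. Benzylation with 26 (K2CO3, acetone) gives dimethyl 2-{(R)-[3-(allyloxy)-4-(benzyloxy)phenyl][4,5-bis(benzyloxy)-2-bromophenyl]methyl}malonate F3, in which no phenoxide can form. A Heck reaction with 18 as in step 8 gives the enol acetate dimethyl 2-{(R)-[3-(allyloxy)-4-(benzyloxy)phenyl][2-[(Z)-2-acetoxy-3-methoxy-3-oxoprop-1-enyl]-4,5-bis(benzyloxy)phenyl]methyl}malonate F4. Methanolysis (K2CO3, MeOH, 0 °C) gives the arylpyruvate dimethyl 2-{(R)-[3-(allyloxy)-4-(benzyloxy)phenyl][4,5-bis(benzyloxy)-2-(3-methoxy-2,3-dioxopropyl)phenyl]methyl}malonate F5. Ring B is then closed by a titanium-templated intramolecular aldol (TiCl4, Et3N, CH2Cl2, −78 °C), where the chelated titanium aldolate is the resting state. This gives 27, where the route is rejoined.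

Step 17 (Still–Gennari olefination). What may go wrong: poor kinetic selectivity, so that the more stable (Z)-enol ether (aryl trans to the ester) is formed, or competing deprotonation at C2–H. The fallback sets the geometry by photochemical equilibration instead of by the olefination. It sets out from phenol 31. Diazo transfer with 33 onto trimethyl phosphonoacetate gives methyl 2-diazo-2-(dimethoxyphosphoryl)acetate F6. Rh2(OAc)4-catalysed O–H insertion into 31 gives dimethyl (1R,2S)-1-{4-(benzyloxy)-3-[1-(dimethoxyphosphoryl)-2-methoxy-2-oxoethoxy]phenyl}-6,7-bis(benzyloxy)-1,2-dihydronaphthalene-2,3-dicarboxylate F7. An ordinary Horner–Wadsworth–Emmons reaction with 9 (LiCl, DBU, MeCN) should give mainly the (Z)-isomer of 36, dimethyl (1R,2S)-1-{4-(benzyloxy)-3-[[(Z)-1-[3,4-bis(benzyloxy)phenyl]-3-methoxy-3-oxoprop-1-en-2-yl]oxy]phenyl}-6,7-bis(benzyloxy)-1,2-dihydronaphthalene-2,3-dicarboxylate F8. Visible-light triplet energy transfer (Ir(ppy)3, blue LEDs, MeCN) should then enrich the isomer whose aryl is cis to the ester, because it is twisted out of conjugation and is the poorer energy acceptor. Separation, with recycling of F8, gives 36, where the route is rejoined.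

Step 8 (Heck reaction). What may go wrong: slow oxidative addition into the electron-rich C–Br bond next to the bulky sulfonylmethyl group, or thermal loss of the enol ester at 100 °C. The fallback builds the side chain by olefination instead of palladium. It sets out from carbinol 13. O–H deprotonation and bromine–lithium exchange (n-BuLi, 2.2 equiv, THF, −78 °C) followed by DMF give 2-{[3-(allyloxy)-4-(methoxymethoxy)phenyl](hydroxy)methyl}-4,5-bis(benzyloxy)benzaldehyde F9 (in equilibrium with its lactol). Horner–Wadsworth–Emmons reaction with methyl 2-acetoxy-2-(dimethoxyphosphoryl)acetate (LiCl, DBU, MeCN) gives methyl (Z)-2-acetoxy-3-{2-[[3-(allyloxy)-4-(methoxymethoxy)phenyl](hydroxy)methyl]-4,5-bis(benzyloxy)phenyl}acrylate F10. Treatment with sulfinic acid 14 as in step 6 converts the carbinol to the sulfone and gives 19, where the route is rejoined.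

**Further compounds**
F1 | step 10 | 2-(allyloxy)-4-{[4,5-bis(benzyloxy)-2-bromophenyl](4-methylbenzenesulfonyl)methyl}phenol (racemic) | Cc1ccc(cc1)S(=O)(=O)C(c1ccc(O)c(OCC=C)c1)c1cc(OCc2ccccc2)c(OCc2ccccc2)cc1Br
F2 | step 10 | dimethyl 2-{(R)-[3-(allyloxy)-4-hydroxyphenyl][4,5-bis(benzyloxy)-2-bromophenyl]methyl}malonate | Brc1cc(OCc2ccccc2)c(OCc2ccccc2)cc1[C@@H](c1ccc(O)c(OCC=C)c1)C(C(=O)OC)C(=O)OC
F3 | step 10 | dimethyl 2-{(R)-[3-(allyloxy)-4-(benzyloxy)phenyl][4,5-bis(benzyloxy)-2-bromophenyl]methyl}malonate | Brc1cc(OCc2ccccc2)c(OCc2ccccc2)cc1[C@@H](c1ccc(OCc2ccccc2)c(OCC=C)c1)C(C(=O)OC)C(=O)OC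
F4 | step 10 | dimethyl 2-{(R)-[3-(allyloxy)-4-(benzyloxy)phenyl][2-[(Z)-2-acetoxy-3-methoxy-3-oxoprop-1-enyl]-4,5-bis(benzyloxy)phenyl]methyl}malonate | COC(=O)/C(OC(C)=O)=C/c1cc(OCc2ccccc2)c(OCc2ccccc2)cc1[C@@H](c1ccc(OCc2ccccc2)c(OCC=C)c1)C(C(=O)OC)C(=O)OC
F5 | step 10 | dimethyl 2-{(R)-[3-(allyloxy)-4-(benzyloxy)phenyl][4,5-bis(benzyloxy)-2-(3-methoxy-2,3-dioxopropyl)phenyl]methyl}malonate | COC(=O)C(=O)Cc1cc(OCc2ccccc2)c(OCc2ccccc2)cc1[C@@H](c1ccc(OCc2ccccc2)c(OCC=C)c1)C(C(=O)OC)C(=O)OC
F6 | step 17 | methyl 2-diazo-2-(dimethoxyphosphoryl)acetate | COC(=O)C(=[N+]=[N-])P(=O)(OC)OC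
F7 | step 17 | dimethyl (1R,2S)-1-{4-(benzyloxy)-3-[1-(dimethoxyphosphoryl)-2-methoxy-2-oxoethoxy]phenyl}-6,7-bis(benzyloxy)-1,2-dihydronaphthalene-2,3-dicarboxylate | COC(=O)C1=Cc2cc(OCc3ccccc3)c(OCc3ccccc3)cc2[C@@H](c2ccc(OCc3ccccc3)c(OC(C(=O)OC)P(=O)(OC)OC)c2)[C@@H]1C(=O)OC
F8 | step 17 | dimethyl (1R,2S)-1-{4-(benzyloxy)-3-[[(Z)-1-[3,4-bis(benzyloxy)phenyl]-3-methoxy-3-oxoprop-1-en-2-yl]oxy]phenyl}-6,7-bis(benzyloxy)-1,2-dihydronaphthalene-2,3-dicarboxylate | COC(=O)C1=Cc2cc(OCc3ccccc3)c(OCc3ccccc3)cc2[C@@H](c2ccc(OCc3ccccc3)c(O/C(=C\c3ccc(OCc4ccccc4)c(OCc4ccccc4)c3)C(=O)OC)c2)[C@@H]1C(=O)OC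
F9 | step 8 | 2-{[3-(allyloxy)-4-(methoxymethoxy)phenyl](hydroxy)methyl}-4,5-bis(benzyloxy)benzaldehyde (racemic) | O=Cc1cc(OCc2ccccc2)c(OCc2ccccc2)cc1C(O)c1ccc(OCOC)c(OCC=C)c1
F10 | step 8 | methyl (Z)-2-acetoxy-3-{2-[[3-(allyloxy)-4-(methoxymethoxy)phenyl](hydroxy)methyl]-4,5-bis(benzyloxy)phenyl}acrylate (racemic) | COC(=O)/C(OC(C)=O)=C/c1cc(OCc2ccccc2)c(OCc2ccccc2)cc1C(O)c1ccc(OCOC)c(OCC=C)c1
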